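The readings are calculated on assumed constants; the scatter is artificial.

I decided to judge this flask by counting its partner, not by its flat readings.

in all of them: substrate 0.20 M
- spring: partner 0.36 M; temperature 0 °C; the very flask that is asked about, followed so far
- dawn: partner 0.24 M; temperature −15 °C; run made earlier
- flask: partner 0.360 M; temperature 0 °C; time 50 min

- spring (time / min: single product / %): 8.00: 60.5; 15.0: 60.1; 20.0: 60.5; 30.0: 60.2; 40.0: 59.9; 50.0: 60.2
- dawn (time / min: single product / %): 2.00: 33.7; 4.00: 31.8; 6.00: 31.3; 8.00: 31.2; 10.0: 31.4; 12.0: 31.4; 15.0: 30.5

(standard deviation of a reading: 0.3 percentage points)

- Thursday's: at 50 min raise the temperature by 25 K, then wait 15 min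
- Sunday's: change nothing and wait 15 min more
- Tuesday's: at 50 min add partner, 100 % of the amount charged, then wait 15 min
- Wednesday's: at 50 min take out 90 % of the by-product then present, then wait 15 min

- additions bring no volume worth counting

1. single product, in percent of the substrate first charged, at 50 min
2. what to do for the largest gain in single product; "none" if nothing gains more than 2 percentage points (Thursday's / Sunday's / Tuesday's / Wednesday's / none)
3. single product present, in percent of the substrate first charged, after Thursday's
4. single product present, in percent of the substrate first charged, after Sunday's

The spring run, which is this flask followed so far, held near 60.2 % from 8.00 min on, so I put that figure for now and after Sunday's. That line did not say where the missing 39.8 % of the substrate stood. I therefore held two amounts against each other: the partner beyond one equivalent, 0.160 M, and the substrate, 0.20 M. Their ratio was 0.800, the surplus per substrate, which counts the further additions the charge can pay for per molecule of substrate.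

In the dawn run the same ratio was 0.200, yet 68.6 % of its substrate stood outside single product, so I took part of it to sit in a form costing no further partner. In the spring run, if the surplus went wholly into further additions, 2.01 per missing molecule would cover the whole gap and leave no room for that form. I therefore took the next whole number, 3, which left a pool of 73.3 % as single product plus that form. I took this as my estimate of the ceiling for Thursday's.

The forecast gave 60.2 %, 60.2 % after Sunday's and 84 % after Thursday's, and it chose Thursday's, saying “warming appears to favour the single product”. I shared that choice but stood lower on the height.

The flask stood at 60.1 % with partner at 0 %, and it gave 60.1 % after Sunday's and 71.1 % after Thursday's, the best option at 11 percentage points.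

    substrate + partner → single product + by-product (k = 1.58 L mol⁻¹ s⁻¹, Ea = 38.0 kJ mol⁻¹)
    partner + double product → triple product + by-product (k = 2.83 L mol⁻¹ s⁻¹, Ea = 40.0 kJ mol⁻¹)
    single product ⇌ isomer of the product (K = 0.191, k = 0.0940 s⁻¹, Ea = 62.0 kJ mol⁻¹, ΔH = −90.0 kJ mol⁻¹)
    partner + triple product → tetra adduct + by-product (k = 1.53 L mol⁻¹ s⁻¹, Ea = 37.0 kJ mol⁻¹)
    partner + single product → double product + by-product (k = 0.0627 L mol⁻¹ s⁻¹, Ea = 39.0 kJ mol⁻¹)
    (constants at 0 °C)

The largest single effect on that gain was the loss of single product to isomer of the product: with that step taken away, the flask stood at 71.2 % and Thursday's brought 0 points. Tetra adduct takes 3 further partners, and in this flask the surplus per substrate of 0.800 over 3 gives 26.7 %, with tetra adduct at 24.5 % at 50.0 min. In the flask charged with 0.61 M of partner, the surplus per substrate was 2.05, which over 3 gives 68.3 %, and tetra adduct held 67.4 %.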